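**Plan**

- Cuts: O1–C2 and C2–C3 come first and open ring C, so that ring B and C2 leave as 4-methoxybenzoic anhydride. C3–C4 follows (methoxymethyl anion + aldehyde), then C5–C6 of ring A, and last C4a–C8a (vinyllithium + squarate carbonyl).
- Enabling feature: C6, C7, C8 and C8a of ring A are four adjacent oxygen-bearing carbons, which is the C4O4 pattern of dimethyl squarate. C5 (the lone C–H) and C4a (carrier of C4) are the two alkene carbons of a 2-metallated acrolein acetal.
- Forward order: C4a–C8a by 1,2-addition, a MOM ether on the future C8a oxygen, and thermal four-to-six ring expansion to ring A. Then the C6 phenol is methylated, C4 is unmasked as the aldehyde, and C3 is added and oxidised to the ketone.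
- Ring C is closed last, and ring B is attached in the same operation, by Allan–Robinson condensation.
- Stereochemistry: the target has no stereocentre. The two carbinol centres met on the way are racemic and are erased by ring opening and by oxidation, so only the torquoselectivity of the ring opening needs control.

Key step: step 3

Remark: flavone numbering (O1, C2–C4, C4a, C5–C8, C8a) is used for the atoms from the first intermediate on, and Bu3SnCH2OMe is treated as a purchasable reagent.

**Step 1**
Reactants: 1 2-bromo-3,3-diethoxyprop-1-ene; 2 dimethyl squarate (3,4-dimethoxycyclobut-3-ene-1,2-dione)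
Product: 5 rac-4-(3,3-diethoxyprop-1-en-2-yl)-4-hydroxy-2,3-dimethoxycyclobut-2-en-1-one, via vinyllithium 3 (not isolated), via lithium alkoxide 4 (not isolated)
Conditions: 1, t-BuLi (2.0 equiv), THF, −78 °C; cannulated into 2 (1.1 equiv), THF, −78 °C; sat. aq. NH4Cl, −78 °C → rt
Reagents that add atoms: none
Why: Halogen–lithium exchange gives the α-lithiated acrolein acetal, which is stable at −78 °C and should add 1,2 to one of the two equivalent squarate carbonyls (organolithium 1,2-addition to a squarate ester), forming C4a–C8a and a racemic carbinol centre that needs no control, while inverse addition suppresses a second addition.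

**Step 2**
Reactants: 5 rac-4-(3,3-diethoxyprop-1-en-2-yl)-4-hydroxy-2,3-dimethoxycyclobut-2-en-1-one
Product: 6 rac-4-(3,3-diethoxyprop-1-en-2-yl)-2,3-dimethoxy-4-(methoxymethoxy)cyclobut-2-en-1-one
Conditions: MOMCl (3 equiv), i-Pr2NEt (4 equiv), Bu4NI (cat.), CH2Cl2, 0 °C → rt
Reagents that add atoms: chloromethyl methyl ether (MOMCl), COCCl
Why: MOM etherification of a tertiary alcohol under non-nucleophilic amine base should leave the vinylogous ester and the diethyl acetal untouched, and it labels the future C8a oxygen so that the two ring A phenol oxygens are different from the moment they appear.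

**Step 3**
Reactants: 6 rac-4-(3,3-diethoxyprop-1-en-2-yl)-2,3-dimethoxy-4-(methoxymethoxy)cyclobut-2-en-1-one
Product: 9 5-(diethoxymethyl)-2,3-dimethoxy-4-(methoxymethoxy)phenol, via dienylketene 7 (not isolated), via cyclohexa-2,4-dienone 8 (not isolated)
Conditions: degassed p-xylene (0.02 M), 138 °C, Ar, base-washed glassware
Reagents that add atoms: none
Why: Heat breaks the C1–C4 σ-bond of the cyclobutenone (the C6···C8a link) in a conrotatory 4π electrocyclic opening to the (Z)-dienylketene 7, in which the former carbinol carbon is C8a and the ketene carbon is C6. A disrotatory 6π electrocyclisation then joins the ketene carbon to the terminal CH2 of the alkenyl group (C5–C6 bond, six-membered carbocycle, ring A) to give dienone 8, whose enolisation to phenol 9 makes the sequence irreversible. This is the Moore ring expansion of squarate-derived 4-alkenyl-4-oxycyclobutenones, known for the free carbinols and for their ethers. No stereocentre is created and the racemic centre of 6 is erased. The selectivity required is torquoselectivity: the donor OMOM group rotates outward, which forces the alkenyl group inward, next to the ketene, where it can close. There is no regiochemical choice, because only one σ-bond lies opposite the ring alkene and the alkenyl unit has a single free terminus, and the ether on C8a leaves C6–OH as the only phenol and blocks air oxidation to a quinone.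

**Step 4**
Reactants: 9 5-(diethoxymethyl)-2,3-dimethoxy-4-(methoxymethoxy)phenol
Product: 10 1-(diethoxymethyl)-3,4,5-trimethoxy-2-(methoxymethoxy)benzene
Conditions: MeI (1.5 equiv), K2CO3 (2 equiv), acetone, 56 °C, Ar
Reagents that add atoms: iodomethane (MeI), CI
Why: Williamson O-methylation of the only free phenol (C6–OH) should be unambiguous, and both acetal-type groups are stable to carbonate base.

**Step 5**
Reactants: 10 1-(diethoxymethyl)-3,4,5-trimethoxy-2-(methoxymethoxy)benzene
Product: 11 3,4,5-trimethoxy-2-(methoxymethoxy)benzaldehyde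
Conditions: PPTS (0.1 equiv), THF–H2O (4:1), rt
Reagents that add atoms: water, O
Why: In this acid-catalysed acetal hydrolysis the dialkyl acetal of an electron-rich benzaldehyde ionises far more readily than an aryl MOM ether, so a weak acid at room temperature should release C4 as the aldehyde and keep the phenol protected.

**Step 6**
Reactants: 11 3,4,5-trimethoxy-2-(methoxymethoxy)benzaldehyde
Product: 13 rac-2-methoxy-1-[3,4,5-trimethoxy-2-(methoxymethoxy)phenyl]ethan-1-ol, via lithium alkoxide 12 (not isolated)
Conditions: Bu3SnCH2OMe (1.5 equiv), n-BuLi (1.4 equiv), THF, −78 °C; then 11, −78 °C; sat. aq. NH4Cl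
Reagents that add atoms: tributyl(methoxymethyl)stannane, CCCC[Sn](CCCC)(CCCC)COC
Why: Tin–lithium exchange gives the α-alkoxy organolithium MeOCH2Li, whose 1,2-addition to the non-enolisable aldehyde forms C3–C4 and a racemic carbinol centre that the next step removes.

**Step 7**
Reactants: 13 rac-2-methoxy-1-[3,4,5-trimethoxy-2-(methoxymethoxy)phenyl]ethan-1-ol
Product: 14 2-methoxy-1-[3,4,5-trimethoxy-2-(methoxymethoxy)phenyl]ethan-1-one
Conditions: Dess–Martin periodinane (1.3 equiv), CH2Cl2, 0 °C → rt
Reagents that add atoms: none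
Why: Dess–Martin oxidation of a secondary benzylic alcohol is mild enough for the fully etherified, electron-rich arene and the MOM group, since no free phenol is present to be oxidised.

**Step 8**
Reactants: 14 2-methoxy-1-[3,4,5-trimethoxy-2-(methoxymethoxy)phenyl]ethan-1-one
Product: 15 1-(2-hydroxy-3,4,5-trimethoxyphenyl)-2-methoxyethan-1-one
Conditions: conc. HCl (cat.), MeOH, 50 °C
Reagents that add atoms: none
Why: Acid-catalysed transacetalisation passes the MOM group to methanol and frees the C8a phenol, which is stabilised by its hydrogen bond to the ketone, while the aryl and alkyl methyl ethers are inert.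

**Step 9**
Reactants: 15 1-(2-hydroxy-3,4,5-trimethoxyphenyl)-2-methoxyethan-1-one; 16 4-methoxybenzoic anhydride
Product: 18 auranetin (3,6,7,8,4'-pentamethoxyflavone), via 1,3-diketone 17 (not isolated)
Conditions: 16 (3 equiv), 4-MeOC6H4CO2Na (1.5 equiv), neat, 175–180 °C, Ar; aq. Na2CO3 wash
Reagents that add atoms: none
Why: In this Allan–Robinson condensation the carboxylate enolises the ω-methoxy ketone, 16 C-aroylates the enolate to diketone 17 (C2–C3), and the phenol adds 6-exo-trig to the new aryl ketone and loses water (O1–C2) to close ring C, with the C3 methoxy group blocking a second aroylation.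

**Compound list**

1 | 2-bromo-3,3-diethoxyprop-1-ene | CCOC(OCC)C(Br)=C | starting material
2 | dimethyl squarate (3,4-dimethoxycyclobut-3-ene-1,2-dione) | COC1=C(OC)C(=O)C1=O | starting material
3 | (3,3-diethoxyprop-1-en-2-yl)lithium | [Li]C(=C)C(OCC)OCC | intermediate
4 | lithium alkoxide of 5 (racemic) | [Li+].CCOC(OCC)C(=C)C1([O-])C(OC)=C(OC)C1=O | intermediate
5 | rac-4-(3,3-diethoxyprop-1-en-2-yl)-4-hydroxy-2,3-dimethoxycyclobut-2-en-1-one | CCOC(OCC)C(=C)C1(O)C(OC)=C(OC)C1=O | intermediate
6 | rac-4-(3,3-diethoxyprop-1-en-2-yl)-2,3-dimethoxy-4-(methoxymethoxy)cyclobut-2-en-1-one | CCOC(OCC)C(=C)C1(OCOC)C(OC)=C(OC)C1=O | intermediate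
7 | (3Z)-5-(diethoxymethyl)-2,3-dimethoxy-4-(methoxymethoxy)hexa-1,3,5-trien-1-one | O=C=C(OC)/C(OC)=C(\C(=C)C(OCC)OCC)OCOC | intermediate
8 | 5-(diethoxymethyl)-2,3-dimethoxy-4-(methoxymethoxy)cyclohexa-2,4-dien-1-one | O=C1CC(C(OCC)OCC)=C(OCOC)C(OC)=C1OC | intermediate
9 | 5-(diethoxymethyl)-2,3-dimethoxy-4-(methoxymethoxy)phenol | CCOC(OCC)c1cc(O)c(OC)c(OC)c1OCOC | intermediate
10 | 1-(diethoxymethyl)-3,4,5-trimethoxy-2-(methoxymethoxy)benzene | CCOC(OCC)c1cc(OC)c(OC)c(OC)c1OCOC | intermediate
11 | 3,4,5-trimethoxy-2-(methoxymethoxy)benzaldehyde | O=Cc1cc(OC)c(OC)c(OC)c1OCOC | intermediate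
12 | lithium alkoxide of 13 (racemic) | [Li+].COCC([O-])c1cc(OC)c(OC)c(OC)c1OCOC | intermediate
13 | rac-2-methoxy-1-[3,4,5-trimethoxy-2-(methoxymethoxy)phenyl]ethan-1-ol | COCC(O)c1cc(OC)c(OC)c(OC)c1OCOC | intermediate
14 | 2-methoxy-1-[3,4,5-trimethoxy-2-(methoxymethoxy)phenyl]ethan-1-one | COCC(=O)c1cc(OC)c(OC)c(OC)c1OCOC | intermediate
15 | 1-(2-hydroxy-3,4,5-trimethoxyphenyl)-2-methoxyethan-1-one | COCC(=O)c1cc(OC)c(OC)c(OC)c1O | intermediate
16 | 4-methoxybenzoic anhydride | COc1ccc(C(=O)OC(=O)c2ccc(OC)cc2)cc1 | starting material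
17 | 1-(2-hydroxy-3,4,5-trimethoxyphenyl)-2-methoxy-3-(4-methoxyphenyl)propane-1,3-dione | COc1ccc(C(=O)C(OC)C(=O)c2cc(OC)c(OC)c(OC)c2O)cc1 | intermediate
18 | auranetin (3,6,7,8-tetramethoxy-2-(4-methoxyphenyl)-4H-chromen-4-one) | COc1ccc(-c2oc3c(OC)c(OC)c(OC)cc3c(=O)c2OC)cc1 | target

Total step count: 9. Longest linear sequence: 9 steps (1 or 2 to 18).

**Steps most likely to fail**

**Step 3 (ring expansion).**
- Risk: the diethyl acetal may ionise or the MOM group may be lost during prolonged heating beside the phenol that is being formed. That phenol may also capture the ketene before the 6π closure.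
- Fallback, from 5 back to 11: the ether is omitted and the two phenols are told apart by hydrogen bonding instead. Free carbinol 5 is heated in degassed p-xylene to 2-(diethoxymethyl)-5,6-dimethoxybenzene-1,4-diol F1. This is hydrolysed at once (1 M HCl, THF) to 2,5-dihydroxy-3,4-dimethoxybenzaldehyde F2, so the fate of the acetal no longer matters. MeI (1 equiv) with K2CO3 in acetone under argon should methylate only the C6 hydroxyl, because the C8a hydroxyl is tied to the aldehyde oxygen, and give 2-hydroxy-3,4,5-trimethoxybenzaldehyde F3. MOMCl/i-Pr2NEt then leads to 11. The same detour also bypasses step 2.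

**Step 6 (methoxymethyl addition).**
- Risk: incomplete tin–lithium exchange would allow competing butyl transfer to the aldehyde, and the α-alkoxy organolithium may decay before it adds.
- Fallback, from 11 back to 13: the C3 carbon and its methoxy group are introduced separately. Corey–Chaykovsky methylenation of 11 (Me3SI, NaH, DMSO–THF) should give 2-[3,4,5-trimethoxy-2-(methoxymethoxy)phenyl]oxirane F4. NaOMe in MeOH at reflux should then open it by SN2 attack at the unhindered CH2 to give 13.

**Step 9 (Allan–Robinson melt).**
- Risk: ether cleavage and charring may occur at 180 °C, and aroyl transfer to the hindered, methoxy-bearing C3 may be sluggish.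
- Fallback, from 11 back to 18 through 17: C3–C4 replaces C2–C3 as the joining bond, so neither a melt nor an acyl transfer is needed.
  - 2-Methoxy-1-(4-methoxyphenyl)ethan-1-one F5 is made by Weinreb ketone synthesis from 4-MeOC6H4MgBr and N,2-dimethoxy-N-methylacetamide.
  - Its lithium enolate (LDA, THF, −78 °C) is added to 11 to give the aldol 3-hydroxy-2-methoxy-1-(4-methoxyphenyl)-3-[3,4,5-trimethoxy-2-(methoxymethoxy)phenyl]propan-1-one F6 as a diastereomer mixture.
  - Dess–Martin oxidation should give 2-methoxy-1-(4-methoxyphenyl)-3-[3,4,5-trimethoxy-2-(methoxymethoxy)phenyl]propane-1,3-dione F7.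
  - HCl in MeOH at 60 °C removes the MOM group to give 17, which cyclodehydrates to 18.

**Further compounds**

F1 | step 3 | 2-(diethoxymethyl)-5,6-dimethoxybenzene-1,4-diol | CCOC(OCC)c1cc(O)c(OC)c(OC)c1O
F2 | step 3 | 2,5-dihydroxy-3,4-dimethoxybenzaldehyde | O=Cc1cc(O)c(OC)c(OC)c1O
F3 | step 3 | 2-hydroxy-3,4,5-trimethoxybenzaldehyde | O=Cc1cc(OC)c(OC)c(OC)c1O
F4 | step 6 | rac-2-[3,4,5-trimethoxy-2-(methoxymethoxy)phenyl]oxirane | COCOc1c(C2CO2)cc(OC)c(OC)c1OC
F5 | step 9 | 2-methoxy-1-(4-methoxyphenyl)ethan-1-one | COCC(=O)c1ccc(OC)cc1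
F6 | step 9 | 3-hydroxy-2-methoxy-1-(4-methoxyphenyl)-3-[3,4,5-trimethoxy-2-(methoxymethoxy)phenyl]propan-1-one (racemic diastereomer mixture) | COc1ccc(C(=O)C(OC)C(O)c2cc(OC)c(OC)c(OC)c2OCOC)cc1
F7 | step 9 | 2-methoxy-1-(4-methoxyphenyl)-3-[3,4,5-trimethoxy-2-(methoxymethoxy)phenyl]propane-1,3-dione | COc1ccc(C(=O)C(OC)C(=O)c2cc(OC)c(OC)c(OC)c2OCOC)cc1
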